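The flask is a stirred vessel that receives its starting material as a steady feed over 3.0 min and is then left until 4.0 h.

| flask | starting material | precatalyst | remark | time |
|---|---|---|---|---|
| birch | 23 mM (fed, over 3.0 min) | 0.87 mol% | run made earlier; the fed solution adds 0.20 times the starting volume |  |
| cedar | 23 mM (fed, over 3.0 min) | 2 mol% | run made earlier; the fed solution adds 0.20 times the starting volume |  |
| maple | 34 mM (fed, over 3.0 min) | 1.3 mol% | run made earlier; the fed solution adds 0.20 times the starting volume |  |
| flask | 23 mM (fed, over 3.0 min) | 1.3 mol% | the fed solution adds 0.20 times the starting volume | 4.0 h |

- birch (time / h: starting material / %, target / %, side product / %): 0.417: 3.2, 5.6, 13.8; 0.833: 0.9, 5.6, 15.3; 1.33: 0, 5.7, 14.8; 1.50: 0, 5.2, 15.7; 2.00: 0.5, 5.2, 16.7; 2.50: 0.3, 6.3, 16.0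
- cedar (time / h: starting material / %, target / %, side product / %): 0.200: 5.1, 12.2, 11.0; 0.333: 3.2, 11.6, 11.8; 0.500: 1.6, 13.2, 14.1; 0.833: 0.4, 12.9, 13.9; 1.33: 0, 13.8, 15.1; 2.50: 0, 12.9, 15.0
- maple (time / h: starting material / %, target / %, side product / %): 0.500: 1.6, 8.8, 11.9; 1.00: 0, 9.3, 12.6; 1.33: 0, 7.1, 12.3; 2.00: 0.4, 8.6, 12.1; 2.50: 0.3, 7.9, 11.0

(readings scatter by 0.5 percentage points)

- every charge counts on the volume at the start, and the solution that is fed holds the whole dose
- the analysis behind the earlier runs scatters by 0.5 percentage points, standard deviation
- the reaction counts as stopped when no species that holds the starting material changes by six tenths of a point or more over the second half of the time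

1. the state of affairs at 4.0 h: stopped, and by what, or still going (forward and back rates have come level / all of the starting material has reacted / it is still moving)
2. conversion of starting material at 4.0 h
3. amount of target at 4.0 h, in percent of the starting material charged
4. amount of side product at 4.0 h, in percent of the starting material charged

1. In the birch run, target reads 5.6 % at 0.417 h and 5.6 % at 0.833 h, while starting material falls from 3.2 % to 0.9 %. Target is thus level within the scatter while starting material still falls, so the next step is to hold the target readings against the catalyst charge.

2. Take the mean target over readings with starting material below 2 %, and divide by the loading. This gives 6.44 for birch, 6.60 for cedar and 6.42 for maple. Their mean is the turnover number N, the target made per precatalyst charged: 6.48.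

3. Maple, at the higher concentration, gives nearly the same N as birch. The flask's reckoned target is therefore N times its loading, 8.43 %.

4. One number is not enough for side product. Its mean, 15.7 % in birch and 14.5 % in cedar, gives 18.0 and 7.26 per unit of loading. The flask's loading lies between those two runs at the same charge, so its side product is placed between those two means.

5. Birch's last starting material reading, 0.3 %, lies below the scatter of 0.5 percentage points, so the flask is expected to have consumed its starting material.

6. The forecast says all of the starting material has reacted, with conversion 100 %, target 8.5 % and side product 15.1 %, on the ground that “Target tracks precatalyst loading”.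

The simulation gives: all of the starting material has reacted, with conversion >99.9 %, target 8.44 % and side product 15.3 %.

    starting material + free catalyst → free catalyst + target (k = 15.0 M⁻¹ s⁻¹)
    starting material → side product (k = 7.90 × 10⁻⁴ s⁻¹)
    precatalyst → free catalyst (k = 0.00870 s⁻¹)
    2 starting material → homo dimer (k = 0.440 M⁻¹ s⁻¹)
    starting material + free catalyst → spent catalyst (k = 2.30 M⁻¹ s⁻¹)

The flask's target over its loading is 6.50, and at 4.00 h spent catalyst stands at 99.6 % of the catalyst charged. A second flask with 5.2 mol% of precatalyst ends with 97.8 % as spent catalyst; N times that loading and that share gives 33.0 %, and that second flask holds 33.2 % of target.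

The runs are simulated on assumed constants.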